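**Plan**

- Retrosynthetic cuts, in order: (1) the ring–CHO bond, because the de-formyl ring is a 4-alkyl-3,5-dimethylphenol with two equivalent ortho positions; (2) the bond between the carbinol carbon C3 and the alkene carbon C4 of the pentenyl chain, giving an (S)-4-arylbutan-2-yl 2,4,6-triisopropylbenzoate and an (E)-2-arylethenyl boronic ester; (3) the aryl–alkyne bond of the first piece (4-iodo-3,5-dimethylphenol + (R)-but-3-yn-2-ol) and the C=C bond of the second (2,5-dihydroxybenzaldehyde + a diborylmethane).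
- Forward: no ring is built, both benzene rings are bought; arm A (steps 1–4) and arm B (steps 5–7) are joined in step 8 by lithiation–borylation with 1,2-metallate shift and C–B oxidation, followed by desilylation, ortho-formylation and deallylation.
- Enabling feature: the only stereocentre is a carbinol carbon that, before the union, carries one H between CH3 and CH2CH2Ar. Its oxygen, as a hindered benzoate, makes this C–H lithiable (polarity reversal of the carbinol carbon) and then serves as leaving group, while the neighbouring sp2 carbon of the E-styryl unit rides on boron and migrates; the boron left on carbon becomes the tertiary OH.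
- Stereochemistry: from (R)-but-3-yn-2-ol (chiral pool); one inversion in the Mitsunobu esterification, then retention (lithiation), retention (borylation), inversion (1,2-shift) and retention (oxidation) should give the (S) tertiary alcohol. The E alkene comes from the boron-Wittig step and is kept by the alkenyl migration.
- Protecting groups: TIPS on the ring-A phenol (inert to s-BuLi, weak director) and allyl on the hydroquinone (stable to base and fluoride, removed by Pd(0) without acid), so that only the ring-A phenol is free when the formyl group is introduced.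

Key step: step 8

Remark: (R)-but-3-yn-2-ol of high enantiomeric purity is taken as the commercial source of chirality; organometallic intermediates are drawn as ligand-free monomers.

**Route**

Step 1
Reactants: 1 4-iodo-3,5-dimethylphenol
Product: 2 (4-iodo-3,5-dimethylphenoxy)triisopropylsilane
Conditions: TIPSCl, imidazole, DMF, rt
Reagents that add atoms: chlorotriisopropylsilane (TIPSCl), CC(C)[Si](Cl)(C(C)C)C(C)C
Why: Standard silylation of a phenol; the bulky TIPS ether is chosen because it should survive s-BuLi and barely directs ortho-metalation.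

Step 2
Reactants: 2 (4-iodo-3,5-dimethylphenoxy)triisopropylsilane; 3 (R)-but-3-yn-2-ol
Product: 4 (2R)-4-[2,6-dimethyl-4-(triisopropylsilyloxy)phenyl]but-3-yn-2-ol
Conditions: PdCl2(PPh3)2 (cat.), CuI (cat.), Et3N/THF (degassed), 60 °C
Reagents that add atoms: none
Why: Sonogashira coupling of the aryl iodide (iodide chosen because of the two flanking methyl groups) with the terminal alkyne; the carbinol stereocentre of 3 is not involved.

Step 3
Reactants: 4 (2R)-4-[2,6-dimethyl-4-(triisopropylsilyloxy)phenyl]but-3-yn-2-ol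
Product: 5 (2R)-4-[2,6-dimethyl-4-(triisopropylsilyloxy)phenyl]butan-2-ol
Conditions: H2 (1 atm), 10% Pd/C, EtOAc, rt
Reagents that add atoms: none
Why: Catalytic hydrogenation saturates the alkyne while the aryl silyl ether and the stereocentre are untouched; a short reaction in EtOAc limits propargylic C–O hydrogenolysis.

Step 4
Reactants: 5 (2R)-4-[2,6-dimethyl-4-(triisopropylsilyloxy)phenyl]butan-2-ol
Product: 6 (2S)-4-[2,6-dimethyl-4-(triisopropylsilyloxy)phenyl]butan-2-yl 2,4,6-triisopropylbenzoate
Conditions: 2,4,6-triisopropylbenzoic acid, PPh3, DIAD, THF, 0 °C → rt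
Reagents that add atoms: 2,4,6-triisopropylbenzoic acid, CC(C)c1cc(C(C)C)c(C(=O)O)c(C(C)C)c1
Why: Mitsunobu esterification, an SN2 displacement of the activated alcohol by the carboxylate, inverts the carbinol centre from R to S and installs the hindered benzoate needed for α-lithiation.

Step 5
Reactants: 7 2,5-dihydroxybenzaldehyde
Product: 8 2,5-bis(allyloxy)benzaldehyde
Conditions: allyl bromide, K2CO3, DMF, 50 °C
Reagents that add atoms: allyl bromide, C=CCBr
Why: Williamson etherification of both phenols; allyl ethers should withstand organolithium/boron, peroxide, fluoride and Mg/Et3N conditions and are removable without acid.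

Step 6
Reactants: 8 2,5-bis(allyloxy)benzaldehyde; 9 bis(4,4,5,5-tetramethyl-1,3,2-dioxaborolan-2-yl)methane
Product: 12 2-[(E)-2-[2,5-bis(allyloxy)phenyl]ethenyl]-4,4,5,5-tetramethyl-1,3,2-dioxaborolane, via lithiated diborylmethane 10 (not isolated), via β-alkoxy diboronate 11 (not isolated)
Conditions: 9, LiTMP (from 2,2,6,6-tetramethylpiperidine + n-BuLi), THF, 0 °C; then 8, −78 °C → rt; aq. NH4Cl
Reagents that add atoms: none
Why: Boron-Wittig olefination: carbanion 10 adds to the aldehyde and syn B–O elimination from adduct 11 should give the E-alkenyl boronate, the aryl group and the remaining boryl group ending up trans.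

Step 7
Reactants: 12 2-[(E)-2-[2,5-bis(allyloxy)phenyl]ethenyl]-4,4,5,5-tetramethyl-1,3,2-dioxaborolane
Product: 14 2-[(E)-2-[2,5-bis(allyloxy)phenyl]ethenyl]-5,5-dimethyl-1,3,2-dioxaborinane, via alkenylboronic acid 13 (not isolated)
Conditions: NaIO4, NH4OAc, acetone/H2O, rt; then neopentyl glycol, MgSO4, CH2Cl2, rt
Reagents that add atoms: 2,2-dimethylpropane-1,3-diol (neopentyl glycol), OCC(C)(C)CO; water, O (its oxygen appears only in intermediate 13)
Why: Periodate cleaves the pinacol unit to the boronic acid, which is re-esterified with the less hindered neopentyl glycol because the crowded organolithium of step 8 needs an accessible boron; the E geometry is not affected.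

Step 8
Reactants: 6 (2S)-4-[2,6-dimethyl-4-(triisopropylsilyloxy)phenyl]butan-2-yl 2,4,6-triisopropylbenzoate; 14 2-[(E)-2-[2,5-bis(allyloxy)phenyl]ethenyl]-5,5-dimethyl-1,3,2-dioxaborinane
Product: 18 (3S,4E)-5-[2,5-bis(allyloxy)phenyl]-1-[2,6-dimethyl-4-(triisopropylsilyloxy)phenyl]-3-methylpent-4-en-3-ol, via α-lithiated benzoate 15 (not isolated), via boronate complex 16 (not isolated), via tertiary allylic boronic ester 17 (not isolated)
Conditions: s-BuLi (1.6 equiv), TMEDA, CPME, −60 °C; then 14 (2 equiv), −60 °C → rt; then 2 M NaOH, 30% H2O2, THF, 0 °C → rt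
Reagents that add atoms: hydrogen peroxide, OO
Why: s-BuLi·TMEDA, pre-complexed to the carbonyl of the hindered benzoate, should remove the carbinol H of 6 with retention to give the configurationally stable α-oxy organolithium 15 (polarity reversal of the carbinol carbon), which attacks boron of 14 with retention to give 16; there the E-alkenyl group migrates from boron to carbon antiperiplanar to the departing benzoate (1,2-metallate shift, inversion at carbon), forming the C3–C4 bond, and the C–B bond of 17 is oxidised to C–OH with retention. The closest known reaction type is the lithiation–borylation of secondary dialkyl 2,4,6-triisopropylbenzoates with neopentyl glycol boronic esters, and of lithiated carbamates with alkenyl boronic esters, followed by peroxide oxidation to tertiary alcohols. No ring is closed. The only new stereocentre, the tertiary carbinol carbon, is controlled by the (S) C–O stereocentre of 6 through this stereospecific sequence, which places OH where H was and the alkenyl group anti to the old C–O bond and so should give (S). The step needs site-selective deprotonation at the O-bound C–H (secured by the proximity effect of the benzoate carbonyl, the bulky and weakly directing OTIPS group, and the absence of any carbonyl or OH in 6), fast irreversible complexation at −60 °C (secured by the unhindered neopentyl glycol ester, used in excess so that it also consumes residual s-BuLi), migration of the sp2 carbon in preference to a ring oxygen, and retention of the E geometry, which a 1,2-shift of an alkenyl group preserves.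

Step 9
Reactants: 18 (3S,4E)-5-[2,5-bis(allyloxy)phenyl]-1-[2,6-dimethyl-4-(triisopropylsilyloxy)phenyl]-3-methylpent-4-en-3-ol
Product: 19 4-[(3S,4E)-5-[2,5-bis(allyloxy)phenyl]-3-hydroxy-3-methylpent-4-en-1-yl]-3,5-dimethylphenol
Conditions: TBAF, THF, 0 °C; aq. NH4Cl
Reagents that add atoms: none
Why: Fluoride-induced cleavage of the aryl silyl ether, with allyl ethers, alkene and tertiary alcohol inert and a buffered work-up to avoid ionisation of the allylic alcohol.

Step 10
Reactants: 19 4-[(3S,4E)-5-[2,5-bis(allyloxy)phenyl]-3-hydroxy-3-methylpent-4-en-1-yl]-3,5-dimethylphenol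
Product: 21 3-[(3S,4E)-5-[2,5-bis(allyloxy)phenyl]-3-hydroxy-3-methylpent-4-en-1-yl]-6-hydroxy-2,4-dimethylbenzaldehyde, via ortho-hydroxymethyl phenol 20 (not isolated)
Conditions: MgCl2, Et3N, (CH2O)n, THF, reflux; work-up with aq. NH4Cl/citric acid (pH about 4)
Reagents that add atoms: paraformaldehyde (formaldehyde), C=O
Why: Magnesium-phenoxide-directed ortho-formylation (Casnati–Skattebøl): the chelated phenoxide is hydroxymethylated at an ortho carbon to 20, whose benzylic alkoxide is oxidised by hydride transfer to a second formaldehyde; the two ortho positions of 19 are equivalent so a single aldehyde is expected, and the basic medium should spare the tertiary allylic alcohol and the allyl ethers.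

Step 11
Reactants: 21 3-[(3S,4E)-5-[2,5-bis(allyloxy)phenyl]-3-hydroxy-3-methylpent-4-en-1-yl]-6-hydroxy-2,4-dimethylbenzaldehyde
Product: 22 3-[(3S,4E)-5-(2,5-dihydroxyphenyl)-3-hydroxy-3-methylpent-4-en-1-yl]-6-hydroxy-2,4-dimethylbenzaldehyde
Conditions: Pd(PPh3)4 (cat.), K2CO3, degassed MeOH, rt, under argon; aq. NaH2PO4
Reagents that add atoms: none
Why: Pd(0) ionises the aryl allyl ethers to π-allyl complexes with phenoxide leaving groups and methanol captures the allyl unit (Tsuji–Trost type deallylation); no acid is used, so the tertiary allylic alcohol and the E-alkene should persist, and air is excluded to protect the hydroquinone.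

**Compound list**

1 | 4-iodo-3,5-dimethylphenol | Cc1cc(O)cc(C)c1I | starting material
2 | (4-iodo-3,5-dimethylphenoxy)triisopropylsilane | Cc1cc(O[Si](C(C)C)(C(C)C)C(C)C)cc(C)c1I | intermediate
3 | (R)-but-3-yn-2-ol | C[C@@H](O)C#C | starting material
4 | (2R)-4-[2,6-dimethyl-4-(triisopropylsilyloxy)phenyl]but-3-yn-2-ol | C[C@@H](O)C#Cc1c(C)cc(O[Si](C(C)C)(C(C)C)C(C)C)cc1C | intermediate
5 | (2R)-4-[2,6-dimethyl-4-(triisopropylsilyloxy)phenyl]butan-2-ol | C[C@@H](O)CCc1c(C)cc(O[Si](C(C)C)(C(C)C)C(C)C)cc1C | intermediate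
6 | (2S)-4-[2,6-dimethyl-4-(triisopropylsilyloxy)phenyl]butan-2-yl 2,4,6-triisopropylbenzoate | C[C@H](OC(=O)c1c(C(C)C)cc(C(C)C)cc1C(C)C)CCc1c(C)cc(O[Si](C(C)C)(C(C)C)C(C)C)cc1C | intermediate
7 | 2,5-dihydroxybenzaldehyde | O=Cc1cc(O)ccc1O | starting material
8 | 2,5-bis(allyloxy)benzaldehyde | O=Cc1cc(OCC=C)ccc1OCC=C | intermediate
9 | bis(4,4,5,5-tetramethyl-1,3,2-dioxaborolan-2-yl)methane | CC1(C)OB(CB2OC(C)(C)C(C)(C)O2)OC1(C)C | starting material
10 | lithio-bis(4,4,5,5-tetramethyl-1,3,2-dioxaborolan-2-yl)methane (in flask) | [Li]C(B1OC(C)(C)C(C)(C)O1)B1OC(C)(C)C(C)(C)O1 | intermediate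
11 | lithium 1-[2,5-bis(allyloxy)phenyl]-2,2-bis(4,4,5,5-tetramethyl-1,3,2-dioxaborolan-2-yl)ethanolate (in flask, racemic) | [Li]OC(c1cc(OCC=C)ccc1OCC=C)C(B1OC(C)(C)C(C)(C)O1)B1OC(C)(C)C(C)(C)O1 | intermediate
12 | 2-[(E)-2-[2,5-bis(allyloxy)phenyl]ethenyl]-4,4,5,5-tetramethyl-1,3,2-dioxaborolane | C=CCOc1ccc(OCC=C)c(/C=C/B2OC(C)(C)C(C)(C)O2)c1 | intermediate
13 | [(E)-2-[2,5-bis(allyloxy)phenyl]ethenyl]boronic acid (not isolated) | C=CCOc1ccc(OCC=C)c(/C=C/B(O)O)c1 | intermediate
14 | 2-[(E)-2-[2,5-bis(allyloxy)phenyl]ethenyl]-5,5-dimethyl-1,3,2-dioxaborinane | C=CCOc1ccc(OCC=C)c(/C=C/B2OCC(C)(C)CO2)c1 | intermediate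
15 | [(2S)-4-[2,6-dimethyl-4-(triisopropylsilyloxy)phenyl]-2-(2,4,6-triisopropylbenzoyloxy)butan-2-yl]lithium (in flask) | C[C@]([Li])(OC(=O)c1c(C(C)C)cc(C(C)C)cc1C(C)C)CCc1c(C)cc(O[Si](C(C)C)(C(C)C)C(C)C)cc1C | intermediate
16 | lithium boronate complex from 15 and 14, (S) at carbon, E-alkenyl on boron (in flask) | C[C@]([B-]1(OCC(C)(C)CO1)/C=C/c1cc(OCC=C)ccc1OCC=C)(OC(=O)c1c(C(C)C)cc(C(C)C)cc1C(C)C)CCc1c(C)cc(O[Si](C(C)C)(C(C)C)C(C)C)cc1C.[Li+] | intermediate
17 | 2-[(3R,4E)-5-[2,5-bis(allyloxy)phenyl]-1-[2,6-dimethyl-4-(triisopropylsilyloxy)phenyl]-3-methylpent-4-en-3-yl]-5,5-dimethyl-1,3,2-dioxaborinane (in flask) | C[C@@](B1OCC(C)(C)CO1)(/C=C/c1cc(OCC=C)ccc1OCC=C)CCc1c(C)cc(O[Si](C(C)C)(C(C)C)C(C)C)cc1C | intermediate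
18 | (3S,4E)-5-[2,5-bis(allyloxy)phenyl]-1-[2,6-dimethyl-4-(triisopropylsilyloxy)phenyl]-3-methylpent-4-en-3-ol | Cc1cc(O[Si](C(C)C)(C(C)C)C(C)C)cc(C)c1CC[C@](C)(O)/C=C/c1cc(OCC=C)ccc1OCC=C | intermediate
19 | 4-[(3S,4E)-5-[2,5-bis(allyloxy)phenyl]-3-hydroxy-3-methylpent-4-en-1-yl]-3,5-dimethylphenol | Cc1cc(O)cc(C)c1CC[C@](C)(O)/C=C/c1cc(OCC=C)ccc1OCC=C | intermediate
20 | 4-[(3S,4E)-5-[2,5-bis(allyloxy)phenyl]-3-hydroxy-3-methylpent-4-en-1-yl]-2-(hydroxymethyl)-3,5-dimethylphenol (in flask, as magnesium salt) | Cc1cc(O)c(CO)c(C)c1CC[C@](C)(O)/C=C/c1cc(OCC=C)ccc1OCC=C | intermediate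
21 | 3-[(3S,4E)-5-[2,5-bis(allyloxy)phenyl]-3-hydroxy-3-methylpent-4-en-1-yl]-6-hydroxy-2,4-dimethylbenzaldehyde | Cc1cc(O)c(C=O)c(C)c1CC[C@](C)(O)/C=C/c1cc(OCC=C)ccc1OCC=C | intermediate
22 | 3-[(3S,4E)-5-(2,5-dihydroxyphenyl)-3-hydroxy-3-methylpent-4-en-1-yl]-6-hydroxy-2,4-dimethylbenzaldehyde | Cc1cc(O)c(C=O)c(C)c1CC[C@](C)(O)/C=C/c1cc(O)ccc1O | target

**Step count and risks**

Total steps: 11. Longest linear sequence: 8 steps (1, 2, 3, 4, 8, 9, 10, 11, from compound 1).

Steps most likely to fail:

Step 8. The deprotonation may be unselective (metalation of the ring or of a benzylic position competing with the O-bound C–H), the hindered organolithium may complex boron too slowly at −60 °C and decompose, or the allylic boronic ester may undergo a 1,3-boron shift before oxidation. The fallback makes the same bond with normal polarity, setting out from 5 and 8 and returning at 18. Oxidation of 5 (Dess–Martin periodinane, CH2Cl2) would give 4-[2,6-dimethyl-4-(triisopropylsilyloxy)phenyl]butan-2-one F1. Ohira–Bestmann homologation of 8 (dimethyl (1-diazo-2-oxopropyl)phosphonate, K2CO3, MeOH) would give 1,4-bis(allyloxy)-2-ethynylbenzene F2. Hydrozirconation of F2 (Cp2Zr(H)Cl, CH2Cl2, rt, the terminal alkyne reacting ahead of the allyl ethers) would give the (E)-alkenylzirconocene chloride F3. Transmetalation with Me2Zn would give the (E)-alkenyl(methyl)zinc F4, which is added to F1 in the presence of Ti(OiPr)4 and a chiral trans-1,2-diaminocyclohexane bis(sulfonamide) diol ligand to give 18. Discrimination between CH3 and CH2CH2Ar in this catalytic asymmetric alkenylation is expected to be moderate only, so enrichment by preparative chiral chromatography is foreseen; the ligand antipode is chosen to deliver the (S) carbinol.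

Step 10. Mg(II) at reflux may ionise the tertiary allylic alcohol, or the formylation may stall at the hydroxymethyl stage. The fallback introduces the formyl group before the fragment union, setting out from 6 (with 14) and returning at 21.
- TBAF would give (2S)-4-(4-hydroxy-2,6-dimethylphenyl)butan-2-yl 2,4,6-triisopropylbenzoate F5.
- MgCl2/Et3N/(CH2O)n would give the salicylaldehyde F6, in which nothing acid- or Lewis-acid-sensitive is present.
- TIPSOTf/2,6-lutidine would give the silyl ether F7.
- HC(OMe)3, cat. PPTS, MeOH would give the dimethyl acetal F8.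
- Lithiation–borylation–oxidation with 14 under the conditions of step 8, through lithiated benzoate F9, boronate complex F10 and boronic ester F11, would give the tertiary alcohol F12.
- TBAF would give the phenol acetal F13, whose o-hydroxyaryl acetal should hydrolyse in dilute aqueous AcOH/THF at 0 °C to 21.

Step 11. π-Allyl palladium may C-allylate the electron-rich phenols, or the hydroquinone may be oxidised in the basic medium. The fallback removes the allyl groups by isomerisation and hydrolysis, setting out from 21 and returning at 22. H2-activated [Ir(cod)(PMePh2)2]PF6 in THF at rt would give the bis[(E)-prop-1-enyl] ether F14; the styrene cannot migrate because C3 is quaternary. Brief treatment with dilute aqueous HCl (pH about 2) in acetone at 0 °C should then hydrolyse the aryl enol ethers to 22.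

**Further compounds**

F1 | step 8 | 4-[2,6-dimethyl-4-(triisopropylsilyloxy)phenyl]butan-2-one | CC(=O)CCc1c(C)cc(O[Si](C(C)C)(C(C)C)C(C)C)cc1C
F2 | step 8 | 1,4-bis(allyloxy)-2-ethynylbenzene | C#Cc1cc(OCC=C)ccc1OCC=C
F3 | step 8 | chloro[(E)-2-[2,5-bis(allyloxy)phenyl]ethenyl]zirconocene (cyclopentadienyl rings drawn σ-bound) | Cl[Zr](/C=C/c1cc(OCC=C)ccc1OCC=C)(C1C=CC=C1)C1C=CC=C1
F4 | step 8 | [(E)-2-[2,5-bis(allyloxy)phenyl]ethenyl](methyl)zinc | C[Zn]/C=C/c1cc(OCC=C)ccc1OCC=C
F5 | step 10 | (2S)-4-(4-hydroxy-2,6-dimethylphenyl)butan-2-yl 2,4,6-triisopropylbenzoate | C[C@H](OC(=O)c1c(C(C)C)cc(C(C)C)cc1C(C)C)CCc1c(C)cc(O)cc1C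
F6 | step 10 | (2S)-4-(3-formyl-4-hydroxy-2,6-dimethylphenyl)butan-2-yl 2,4,6-triisopropylbenzoate | C[C@H](OC(=O)c1c(C(C)C)cc(C(C)C)cc1C(C)C)CCc1c(C)cc(O)c(C=O)c1C
F7 | step 10 | (2S)-4-[3-formyl-2,6-dimethyl-4-(triisopropylsilyloxy)phenyl]butan-2-yl 2,4,6-triisopropylbenzoate | C[C@H](OC(=O)c1c(C(C)C)cc(C(C)C)cc1C(C)C)CCc1c(C)cc(O[Si](C(C)C)(C(C)C)C(C)C)c(C=O)c1C
F8 | step 10 | (2S)-4-[3-(dimethoxymethyl)-2,6-dimethyl-4-(triisopropylsilyloxy)phenyl]butan-2-yl 2,4,6-triisopropylbenzoate | C[C@H](OC(=O)c1c(C(C)C)cc(C(C)C)cc1C(C)C)CCc1c(C)cc(O[Si](C(C)C)(C(C)C)C(C)C)c(C(OC)OC)c1C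
F9 | step 10 | α-lithiated benzoate from F8 (in flask) | C[C@]([Li])(OC(=O)c1c(C(C)C)cc(C(C)C)cc1C(C)C)CCc1c(C)cc(O[Si](C(C)C)(C(C)C)C(C)C)c(C(OC)OC)c1C
F10 | step 10 | lithium boronate complex from F9 and 14 (in flask) | C[C@]([B-]1(OCC(C)(C)CO1)/C=C/c1cc(OCC=C)ccc1OCC=C)(OC(=O)c1c(C(C)C)cc(C(C)C)cc1C(C)C)CCc1c(C)cc(O[Si](C(C)C)(C(C)C)C(C)C)c(C(OC)OC)c1C.[Li+]
F11 | step 10 | tertiary allylic neopentyl glycol boronic ester from F10 (in flask) | C[C@@](B1OCC(C)(C)CO1)(/C=C/c1cc(OCC=C)ccc1OCC=C)CCc1c(C)cc(O[Si](C(C)C)(C(C)C)C(C)C)c(C(OC)OC)c1C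
F12 | step 10 | (3S,4E)-5-[2,5-bis(allyloxy)phenyl]-1-[3-(dimethoxymethyl)-2,6-dimethyl-4-(triisopropylsilyloxy)phenyl]-3-methylpent-4-en-3-ol | Cc1cc(O[Si](C(C)C)(C(C)C)C(C)C)c(C(OC)OC)c(C)c1CC[C@](C)(O)/C=C/c1cc(OCC=C)ccc1OCC=C
F13 | step 10 | 4-[(3S,4E)-5-[2,5-bis(allyloxy)phenyl]-3-hydroxy-3-methylpent-4-en-1-yl]-2-(dimethoxymethyl)-3,5-dimethylphenol | Cc1cc(O)c(C(OC)OC)c(C)c1CC[C@](C)(O)/C=C/c1cc(OCC=C)ccc1OCC=C
F14 | step 11 | 3-[(3S,4E)-5-[2,5-bis[(E)-prop-1-enyloxy]phenyl]-3-hydroxy-3-methylpent-4-en-1-yl]-6-hydroxy-2,4-dimethylbenzaldehyde | Cc1cc(O)c(C=O)c(C)c1CC[C@](C)(O)/C=C/c1cc(O/C=C/C)ccc1O/C=C/C
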